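## Analysis of the target

Numbering: C1 is the carboxyl carbon, C2 its methylene, C3–C6 are the ring carbons (O2 on C3, O1 on C6), and C7–C16 form the side chain that ends in the phenyl ring.

The target is a monocyclic 1,2-dioxane with a CH2CO2H arm on C3, a methyl on C4, and a methyl plus a 2-methyl-10-phenyldecyl chain on the fully substituted C6. It has four stereocentres: (3S,4S,6R) in the ring and (8R) in the chain. The C3 arm, the C4 methyl and the C7 chain sit on one face of the ring and the C6 methyl on the other. C8 is insulated from the ring by the C7 methylene and cannot be controlled from it.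

The O–O bond excludes low-valent metals, hydride reagents, hydrogenation over palladium, phosphines and organometallic nucleophiles once it is in place. The hydrogen on C3 is open to base-induced Kornblum–DeLaMare cleavage, and a β-peroxy carbonyl group can lose the peroxide by elimination under base.

The difficulties are the tetrasubstituted peroxy carbon C6 of fixed configuration, its relation to C3 across the O–O bond, and the remote C8. The route rests on one feature: C4–C5 is the only ring C–C bond that lies between the two oxygen-bearing stereocentres. If this bond is made last, C3 and C6 can be built on separate fragments, joined through O1–O2, and C4 set afterwards on the finished ring.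

## Retrosynthetic reasoning

**C1 oxidation level (24 ⇒ 22 ⇒ 21).** The acid is taken back to primary alcohol 22 and its silyl ether 21. A β-peroxy carbonyl group is fragile toward base, so C1 stays at the alcohol level until the end. The forward steps must be a desilylation and an oxidation that never become basic.

**C4 stereocentre (21 ⇒ 20).** The C4–H and C5–H bonds are removed, giving ring alkene 20. C4 is the only ring stereocentre without oxygen; making it sp2 removes it from the fragment-joining problem. The forward reduction must add hydrogen to C=C without touching O–O, from the face opposite the C3 arm and the C7 chain.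

**Ring closure (20 ⇒ 19).** The C4=C5 bond is cut by retro-metathesis to acyclic peroxide 19, which carries an isopropenyl group on C3 and a vinyl group on C6. Cutting C3–C4 or C5–C6 instead would demand stereocontrolled C–C formation at a peroxy carbon. Closing the ring through a C–O bond would require cyclisation onto the tertiary C6. The forward step must run olefin metathesis faster than any reaction of the O–O bond.

**Vinyl group on C6 (19 ⇒ 18 ⇒ 17).** The vinyl group is traced to aldehyde 18 and that to 1,2-diol 17. A vinyl group cannot be present while the C6–O bond is made, because the centre would then be tertiary and allylic and would ionise. The diol is what an epoxide leaves behind on opening.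

**Peroxide linkage (17 ⇒ 9 + 16).** The C3–O2 bond is cut. C6 is tertiary and cannot be displaced; C3 is secondary and can be substituted with inversion. The hydroperoxide of 9 must attack C3 of mesylate 16 directly, not the alkene terminus, and in preference to the two hydroxyl groups.

**C6–O1 bond (9 ⇒ 8 ⇒ 7).** The tertiary hydroperoxide comes from epoxy alcohol 8 by ring-opening at the tertiary carbon with inversion. Epoxide 8 comes from E-allylic alcohol 7 by Sharpless epoxidation, which fixes the absolute configuration at C6.

**Trisubstituted alkene (7 ⇒ 5 ⇒ 4).** The C6–CH3 and C5–C bonds are cut across alkyne 5. A syn carbometalation guarantees the E geometry on which the C6 configuration depends. Alkyne 5 comes from aldehyde 4 by one-carbon homologation.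

**Chain (4 ⇒ 3 ⇒ 1 + 2).** The C11–C12 bond is cut as an alkene (3), made by cross-metathesis of the trisubstituted olefin of 1 with terminal olefin 2. C8 is bought with 1 and never touched.

**C3 fragment (16 ⇒ 15 ⇒ 14 ⇒ 12 + 13; 12 ⇒ 11 ⇒ 10).** The C3–C4 bond comes from addition of 13 to aldehyde 12. The racemic alcohol 14 is resolved to 15. Aldehyde 12 comes from diol 10 by monoprotection and oxidation.

## Alternatives that were turned down

**Alternative 1:** Both C–O bonds (C3–O2 and C6–O1) are cut at once, back to the cyclic diene A2. Its diene termini become C3 and C6, and its remaining two sp2 carbons become stubs for the C3 arm and the C7 chain.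
- Forward key step: [4+2] addition of 1O2 to A2, anti to the ring methyl, gives the bicyclic endoperoxide A1.
- For it: one step makes the dioxane ring and both C–O bonds. The bicycle forces the two bridgehead substituents cis, and anti addition puts the C4 methyl on the correct face. On stereochemical economy this plan is stronger than the chosen one: three ring stereocentres follow from one, with no substitution at a hindered carbon and no late reduction.
- Against it: A2 must be made enantiopure, is volatile, and can isomerise; the ene reaction of 1O2 at its allylic C–H bonds competes. Cleaving the carbon bridge of A1 leaves two aldehydes to be told apart, one on a peroxy carbon that bears a hydrogen. The C3 stub then needs a one-carbon homologation, and the whole C7–C16 chain, with C8, must be built on the peroxide.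
- Comparison: the chosen route offers convergence instead. C8 is in place before any peroxide exists, and only three steps follow ring closure.

**Alternative 2:** The two C–CH3 bonds at C4 and C8 are cut, using the hidden symmetry of C4–C5–C6–C7–C8 about a masked C6 ketone.
- Forward key step: the bis-enolate of bis-imide A4 (NaN(SiMe3)2) is methylated at both ends with CH3I to give A3.
- For it: this is the most dependable control of C4 and C8 of any plan considered. It is stronger than the chosen route at C4, which depends on facial selectivity in a late reduction.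
- Against it: the key step forms no ring and neither C–O bond. The two identical ends of A3 must then be differentiated, which is statistical. C6 must be converted from a ketone into a methyl-bearing peroxy carbon through a tertiary cation, with no control. A later peroxide ring closure would also have to set C3.
- Comparison: the chosen route puts its effort into C6, C3 and the ring, which this plan leaves open, and takes C8 from the chiral pool.

**Alternative 3:** C4–C5, C6–O1 and C3–O2 are cut in one operation to three components: propanal A7 (as a chiral enamine), alkene A6 and O2.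
- Forward key step: the enamine radical cation adds to the CH2 terminus of A6, the tertiary C6 radical captures O2, and the hydroperoxide closes on the C3 carbonyl to give lactol A5.
- For it: step economy is far better than in the chosen route; the ring and C4 arise in one step and C8 comes with A6.
- Against it: the C6 radical is planar and remote from the catalyst, so both C6 epimers must be expected. O2 can also intercept the enamine radical cation itself. C3 is left as an anomeric mixture, and a nucleophile adding to the derived peroxycarbenium ion should enter anti to the C4 methyl, which is the wrong 3,4-relation.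
- Comparison: the chosen route is longer, but each stereocentre has a named control element and C3 and C6 are fixed before the ring is closed.

Key step: step 15

Remark on the chemistry: 1 is assumed to be of high enantiomeric purity (or upgraded beforehand), because C8 is carried through unchanged; 2 supplies C12–C16 and the phenyl ring.

## Route

Step 1
Reactants: 1 (3R)-3,7-dimethyloct-6-enal [(R)-citronellal]; 2 6-phenylhex-1-ene
Product: 3 (3R)-3-methyl-11-phenylundec-6-enal (E/Z mixture)
Conditions: 2 (3 equiv), RuCl2(=CHPh)(PCy3)(H2IMes) (second-generation Grubbs catalyst, 3 mol%), CH2Cl2, 40 °C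
Reagents that add atoms: none
Why: Olefin cross-metathesis exchanges the isopropylidene end of 1 for the alkylidene of terminal olefin 2, and loss of volatile 2-methylpropene drives it; the aldehyde is tolerated and C3 of 1 is untouched. The alkene geometry does not matter because the bond is hydrogenated next.

Step 2
Reactants: 3 (3R)-3-methyl-11-phenylundec-6-enal
Product: 4 (3R)-3-methyl-11-phenylundecanal
Conditions: H2 (1 atm), 10% Pd/C, EtOAc, rt
Reagents that add atoms: none
Why: Heterogeneous hydrogenation of an isolated disubstituted alkene; at 1 atm in ethyl acetate neither the aliphatic aldehyde nor the arene should be reduced.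

Step 3
Reactants: 4 (3R)-3-methyl-11-phenylundecanal
Product: 5 (4R)-4-methyl-12-phenyldodec-1-yne
Conditions: dimethyl (1-diazo-2-oxopropyl)phosphonate (1.3 equiv), K2CO3 (2 equiv), MeOH, 0 °C to rt
Reagents that add atoms: dimethyl (1-diazo-2-oxopropyl)phosphonate, CC(=O)C(=[N+]=[N-])P(=O)(OC)OC
Why: Seyferth–Gilbert homologation in the Ohira–Bestmann variant turns the aldehyde into the terminal alkyne; the stereocentre is β to the carbonyl and cannot be epimerised by the carbonate base.

Step 4
Reactants: 5 (4R)-4-methyl-12-phenyldodec-1-yne
Product: 7 (2E,5R)-3,5-dimethyl-13-phenyltridec-2-en-1-ol, via alkenyl(dimethyl)alane 6 (not isolated)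
Conditions: AlMe3 (2.5 equiv), ZrCl2(C5H5)2 (0.25 equiv), CH2Cl2, 0 °C to rt; then (CH2O)n, rt; 1 M HCl
Reagents that add atoms: trimethylaluminium, C[Al](C)C; formaldehyde (as paraformaldehyde), C=O
Why: Negishi zirconium-catalysed carboalumination adds CH3 and Al syn across the alkyne with CH3 on the internal carbon (C6), and the alkenylalane is hydroxymethylated with retention, so the trisubstituted alkene is formed as the E isomer.

Step 5
Reactants: 7 (2E,5R)-3,5-dimethyl-13-phenyltridec-2-en-1-ol
Product: 8 [(2S,3S)-3-methyl-3-[(2R)-2-methyl-10-phenyldecyl]oxiran-2-yl]methanol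
Conditions: Ti(OiPr)4 (10 mol%), L-(+)-DET (12 mol%), t-BuOOH (2 equiv, anhydrous), 4 Å MS, CH2Cl2, −20 °C
Reagents that add atoms: tert-butyl hydroperoxide, CC(C)(C)OO
Why: Sharpless asymmetric epoxidation; with L-(+)-tartrate an E-3-methylalk-2-en-1-ol is epoxidised in the same sense as geraniol to its (2S,3S)-epoxide, so C6 becomes S under reagent control, with no influence expected from the remote C8.

Step 6
Reactants: 8 [(2S,3S)-3-methyl-3-[(2R)-2-methyl-10-phenyldecyl]oxiran-2-yl]methanol
Product: 9 (2S,3R,5R)-3-hydroperoxy-3,5-dimethyl-13-phenyltridecane-1,2-diol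
Conditions: H2O2 (ca. 10 equiv, dried ethereal solution), H3PMo12O40·xH2O (3 mol%), Et2O, rt
Reagents that add atoms: hydrogen peroxide, OO
Why: Acid-catalysed perhydrolysis of a trisubstituted epoxide: H2O2 enters at the tertiary carbon, which carries the positive charge best, anti to the departing oxygen, so C6 is inverted to R while C5 keeps its C–O bond. Any leakage of configuration would appear later as the separable 3,6-trans ring isomer.

Step 7
Reactants: 10 propane-1,3-diol
Product: 11 3-{[tert-butyl(dimethyl)silyl]oxy}propan-1-ol
Conditions: NaH (1.0 equiv), THF, rt; then t-BuMe2SiCl (1.0 equiv), rt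
Reagents that add atoms: tert-butyl(chloro)dimethylsilane, CC(C)(C)[Si](C)(C)Cl
Why: Monosilylation of a symmetric diol through its sparingly soluble monosodium alkoxide, which reacts as it dissolves and so favours the mono-ether.

Step 8
Reactants: 11 3-{[tert-butyl(dimethyl)silyl]oxy}propan-1-ol
Product: 12 3-{[tert-butyl(dimethyl)silyl]oxy}propanal
Conditions: TEMPO (10 mol%), PhI(OAc)2 (1.1 equiv), CH2Cl2, rt
Reagents that add atoms: none
Why: Oxoammonium-mediated oxidation of a primary alcohol stops at the aldehyde in anhydrous CH2Cl2 and leaves the silyl ether alone; the aldehyde is used promptly.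

Step 9
Reactants: 12 3-{[tert-butyl(dimethyl)silyl]oxy}propanal; 13 isopropenylmagnesium bromide
Product: 14 rac-5-{[tert-butyl(dimethyl)silyl]oxy}-2-methylpent-1-en-3-ol
Conditions: 13 (1.2 equiv), THF, −78 to 0 °C; aq. NH4Cl
Reagents that add atoms: none
Why: Grignard addition to an aldehyde forms the C3–C4 bond and the carbinol as a racemate.

Step 10
Reactants: 14 rac-5-{[tert-butyl(dimethyl)silyl]oxy}-2-methylpent-1-en-3-ol
Product: 15 (3R)-5-{[tert-butyl(dimethyl)silyl]oxy}-2-methylpent-1-en-3-ol
Conditions: Ti(OiPr)4 (10 mol%), L-(+)-DIPT (15 mol%), t-BuOOH (0.6 equiv), 4 Å MS, CH2Cl2, −20 °C; to be stopped a little past half conversion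
Reagents that add atoms: none
Why: Sharpless kinetic resolution: with L-(+)-tartrate the (S)-enantiomer of a secondary allylic alcohol is epoxidised fast and the (R)-enantiomer is recovered, which is separated from the polar epoxy alcohol by chromatography.

Step 11
Reactants: 15 (3R)-5-{[tert-butyl(dimethyl)silyl]oxy}-2-methylpent-1-en-3-ol
Product: 16 (3R)-5-{[tert-butyl(dimethyl)silyl]oxy}-2-methylpent-1-en-3-yl methanesulfonate
Conditions: MsCl (1.2 equiv), Et3N (1.5 equiv), CH2Cl2, −30 to −10 °C; cold work-up, used crude at once
Reagents that add atoms: methanesulfonyl chloride, CS(=O)(=O)Cl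
Why: Sulfonylation forms an O–S bond and leaves the C3–O bond and its configuration intact; the allylic mesylate is kept cold and not stored to avoid ionisation.

Step 12
Reactants: 9 (2S,3R,5R)-3-hydroperoxy-3,5-dimethyl-13-phenyltridecane-1,2-diol; 16 (3R)-5-{[tert-butyl(dimethyl)silyl]oxy}-2-methylpent-1-en-3-yl methanesulfonate
Product: 17 (2S,3R,5R)-3-{[(3S)-5-{[tert-butyl(dimethyl)silyl]oxy}-2-methylpent-1-en-3-yl]peroxy}-3,5-dimethyl-13-phenyltridecane-1,2-diol
Conditions: CsOH·H2O (1.05 equiv), DMF, 0 °C; then 16 (1.3 equiv), 0 °C to rt
Reagents that add atoms: none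
Why: Alkylation of a hydroperoxide with a secondary sulfonate (Williams–Mosher-type SN2) inverts C3 from R to S. One equivalent of base deprotonates only the hydroperoxide (pKa about 12–13 against 16–17 for the alcohols), and the peroxide anion is an α-effect nucleophile of low basicity, which favours substitution over elimination.

Step 13
Reactants: 17 (2S,3R,5R)-3-{[(3S)-5-{[tert-butyl(dimethyl)silyl]oxy}-2-methylpent-1-en-3-yl]peroxy}-3,5-dimethyl-13-phenyltridecane-1,2-diol
Product: 18 (2R,4R)-2-{[(3S)-5-{[tert-butyl(dimethyl)silyl]oxy}-2-methylpent-1-en-3-yl]peroxy}-2,4-dimethyl-12-phenyldodecanal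
Conditions: NaIO4 (1.5 equiv), THF/pH 7 buffer (NaH2PO4/Na2HPO4), 0 °C to rt
Reagents that add atoms: none
Why: Malaprade glycol cleavage removes the terminal carbon and leaves C5 as an aldehyde on C6; periodate does not attack dialkyl peroxides, and the aldehyde has no α-hydrogen, so it can neither enolise nor epimerise.

Step 14
Reactants: 18 (2R,4R)-2-{[(3S)-5-{[tert-butyl(dimethyl)silyl]oxy}-2-methylpent-1-en-3-yl]peroxy}-2,4-dimethyl-12-phenyldodecanal
Product: 19 tert-butyl(dimethyl){[(3S)-4-methyl-3-{[(3R,5R)-3,5-dimethyl-13-phenyltridec-1-en-3-yl]peroxy}pent-4-en-1-yl]oxy}silane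
Conditions: Ph3PCH3Br (1.5 equiv), KN(SiMe3)2 (1.4 equiv), THF, 0 °C; then 18, −78 to 0 °C
Reagents that add atoms: methyltriphenylphosphonium bromide, C[P+](c1ccccc1)(c1ccccc1)c1ccccc1.[Br-]
Why: Wittig methylenation of a non-enolisable aldehyde; at low temperature the ylide adds to the carbonyl much faster than it can attack the hindered dialkyl peroxide or abstract the unactivated hydrogen on C3.

Step 15
Reactants: 19 tert-butyl(dimethyl){[(3S)-4-methyl-3-{[(3R,5R)-3,5-dimethyl-13-phenyltridec-1-en-3-yl]peroxy}pent-4-en-1-yl]oxy}silane
Product: 20 tert-butyl(dimethyl){2-[(3S,6R)-4,6-dimethyl-6-[(2R)-2-methyl-10-phenyldecyl]-3,6-dihydro-1,2-dioxin-3-yl]ethoxy}silane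
Conditions: RuCl2(=CHPh)(PCy3)(H2IMes) (second-generation Grubbs catalyst, 5–10 mol%), CH2Cl2 (0.005 M), 40 °C, argon sparge
Reagents that add atoms: none
Why: Ring-closing olefin metathesis by the Chauvin mechanism: after loss of PCy3 the ruthenium benzylidene undergoes [2+2] and retro-[2+2] with the less substituted vinyl group on C6, which places ruthenium on C5. This alkylidene adds across the isopropenyl group on C3 (C5 to C4, ruthenium to the terminal CH2), and collapse of the ruthenacyclobutane gives the C4=C5 bond and Ru=CH2, which carries the chain while the two terminal CH2 groups leave as ethene. The closest known reaction type is the ring closure of 1,7-dienes with allylic heteroatoms in the tether to six-membered rings with a trisubstituted alkene, together with the known tolerance of dialkyl peroxides toward ruthenium alkylidenes. The ring is the six-membered 3,6-dihydro-1,2-dioxine, closed by C=C formation across a tether (C3–O2–O1–C6) that is already complete. No stereocentre is made or touched; C6 has no hydrogen and the C3–H is not acidic under these neutral conditions. The step needs chemoselectivity only: metathesis must outrun O–O cleavage and oligomerisation. The fully substituted C6 (gem-dialkyl effect) and the gauche C–O–O–C dihedral bring the two alkenes together, high dilution suppresses intermolecular metathesis, and a secondary–tertiary dialkyl peroxide is a poor ligand and a poor oxidant for the divalent ruthenium centre. Sparging removes ethene, and the trisubstituted ring alkene is too hindered to re-enter metathesis.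

Step 16
Reactants: 20 tert-butyl(dimethyl){2-[(3S,6R)-4,6-dimethyl-6-[(2R)-2-methyl-10-phenyldecyl]-3,6-dihydro-1,2-dioxin-3-yl]ethoxy}silane
Product: 21 tert-butyl(dimethyl){2-[(3S,4S,6R)-4,6-dimethyl-6-[(2R)-2-methyl-10-phenyldecyl]-1,2-dioxan-3-yl]ethoxy}silane
Conditions: KO2CN=NCO2K (large excess, in portions), AcOH, MeOH/CH2Cl2, 0 °C to rt
Reagents that add atoms: none
Why: Diimide reduction transfers two hydrogens syn through a cyclic transition state and does not cleave O–O. Allylic strain with the C4 methyl pushes the C3 side chain pseudoaxial, so it and the C7 chain shield one face and hydrogen should arrive on the face of the C6 methyl, which places the C4 methyl cis to the C3 arm (4S).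

Step 17
Reactants: 21 tert-butyl(dimethyl){2-[(3S,4S,6R)-4,6-dimethyl-6-[(2R)-2-methyl-10-phenyldecyl]-1,2-dioxan-3-yl]ethoxy}silane
Product: 22 2-[(3S,4S,6R)-4,6-dimethyl-6-[(2R)-2-methyl-10-phenyldecyl]-1,2-dioxan-3-yl]ethan-1-ol
Conditions: HF·pyridine, THF/pyridine, 0 °C to rt
Reagents that add atoms: none
Why: Fluoride-driven cleavage of the primary silyl ether under mildly acidic, non-basic conditions, which avoids base-induced cleavage of the peroxide at C3–H.

Step 18
Reactants: 22 2-[(3S,4S,6R)-4,6-dimethyl-6-[(2R)-2-methyl-10-phenyldecyl]-1,2-dioxan-3-yl]ethan-1-ol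
Product: 24 2-[(3S,4S,6R)-4,6-dimethyl-6-[(2R)-2-methyl-10-phenyldecyl]-1,2-dioxan-3-yl]acetic acid (target), via dioxanylacetaldehyde 23 (not isolated)
Conditions: TEMPO (0.2 equiv), PhI(OAc)2 (2.5 equiv), MeCN/H2O (1:1), rt
Reagents that add atoms: water, O
Why: Oxoammonium oxidation of the primary alcohol to the aldehyde and, through its hydrate, on to the acid in one flask. The medium stays neutral to weakly acidic, so the β-peroxy carbonyl intermediate should not lose the peroxide by elimination, and the O–O bond is inert to this oxidant.

## Compound list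

1 | (3R)-3,7-dimethyloct-6-enal [(R)-citronellal] | C[C@H](CCC=C(C)C)CC=O | starting material
2 | 6-phenylhex-1-ene | C=CCCCCc1ccccc1 | starting material
3 | (3R)-3-methyl-11-phenylundec-6-enal (E/Z mixture) | C[C@H](CCC=CCCCCc1ccccc1)CC=O | intermediate
4 | (3R)-3-methyl-11-phenylundecanal | C[C@H](CCCCCCCCc1ccccc1)CC=O | intermediate
5 | (4R)-4-methyl-12-phenyldodec-1-yne | C[C@H](CCCCCCCCc1ccccc1)CC#C | intermediate
6 | dimethyl[(1E,4R)-2,4-dimethyl-12-phenyldodec-1-en-1-yl]alumane | C[C@H](CCCCCCCCc1ccccc1)C/C(C)=C/[Al](C)C | intermediate (not isolated)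
7 | (2E,5R)-3,5-dimethyl-13-phenyltridec-2-en-1-ol | C[C@H](CCCCCCCCc1ccccc1)C/C(C)=C/CO | intermediate
8 | [(2S,3S)-3-methyl-3-[(2R)-2-methyl-10-phenyldecyl]oxiran-2-yl]methanol | C[C@H](CCCCCCCCc1ccccc1)C[C@]2(C)O[C@H]2CO | intermediate
9 | (2S,3R,5R)-3-hydroperoxy-3,5-dimethyl-13-phenyltridecane-1,2-diol | C[C@H](CCCCCCCCc1ccccc1)C[C@](C)([C@@H](O)CO)OO | intermediate
10 | propane-1,3-diol | OCCCO | starting material
11 | 3-{[tert-butyl(dimethyl)silyl]oxy}propan-1-ol | OCCCO[Si](C)(C)C(C)(C)C | intermediate
12 | 3-{[tert-butyl(dimethyl)silyl]oxy}propanal | O=CCCO[Si](C)(C)C(C)(C)C | intermediate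
13 | isopropenylmagnesium bromide | C=C(C)[Mg]Br | starting material
14 | rac-5-{[tert-butyl(dimethyl)silyl]oxy}-2-methylpent-1-en-3-ol (racemate) | C=C(C)C(O)CCO[Si](C)(C)C(C)(C)C | intermediate
15 | (3R)-5-{[tert-butyl(dimethyl)silyl]oxy}-2-methylpent-1-en-3-ol | O[C@H](CCO[Si](C)(C)C(C)(C)C)C(C)=C | intermediate
16 | (3R)-5-{[tert-butyl(dimethyl)silyl]oxy}-2-methylpent-1-en-3-yl methanesulfonate | CS(=O)(=O)O[C@H](CCO[Si](C)(C)C(C)(C)C)C(C)=C | intermediate
17 | (2S,3R,5R)-3-{[(3S)-5-{[tert-butyl(dimethyl)silyl]oxy}-2-methylpent-1-en-3-yl]peroxy}-3,5-dimethyl-13-phenyltridecane-1,2-diol | C[C@H](CCCCCCCCc1ccccc1)C[C@](C)([C@@H](O)CO)OO[C@@H](CCO[Si](C)(C)C(C)(C)C)C(C)=C | intermediate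
18 | (2R,4R)-2-{[(3S)-5-{[tert-butyl(dimethyl)silyl]oxy}-2-methylpent-1-en-3-yl]peroxy}-2,4-dimethyl-12-phenyldodecanal | C[C@H](CCCCCCCCc1ccccc1)C[C@](C)(C=O)OO[C@@H](CCO[Si](C)(C)C(C)(C)C)C(C)=C | intermediate
19 | tert-butyl(dimethyl){[(3S)-4-methyl-3-{[(3R,5R)-3,5-dimethyl-13-phenyltridec-1-en-3-yl]peroxy}pent-4-en-1-yl]oxy}silane | C[C@H](CCCCCCCCc1ccccc1)C[C@](C)(C=C)OO[C@@H](CCO[Si](C)(C)C(C)(C)C)C(C)=C | intermediate
20 | tert-butyl(dimethyl){2-[(3S,6R)-4,6-dimethyl-6-[(2R)-2-methyl-10-phenyldecyl]-3,6-dihydro-1,2-dioxin-3-yl]ethoxy}silane | C[C@H](CCCCCCCCc1ccccc1)C[C@]1(C)C=C(C)[C@H](CCO[Si](C)(C)C(C)(C)C)OO1 | intermediate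
21 | tert-butyl(dimethyl){2-[(3S,4S,6R)-4,6-dimethyl-6-[(2R)-2-methyl-10-phenyldecyl]-1,2-dioxan-3-yl]ethoxy}silane | C[C@H](CCCCCCCCc1ccccc1)C[C@]1(C)C[C@H](C)[C@H](CCO[Si](C)(C)C(C)(C)C)OO1 | intermediate
22 | 2-[(3S,4S,6R)-4,6-dimethyl-6-[(2R)-2-methyl-10-phenyldecyl]-1,2-dioxan-3-yl]ethan-1-ol | C[C@H](CCCCCCCCc1ccccc1)C[C@]1(C)C[C@H](C)[C@H](CCO)OO1 | intermediate
23 | 2-[(3S,4S,6R)-4,6-dimethyl-6-[(2R)-2-methyl-10-phenyldecyl]-1,2-dioxan-3-yl]acetaldehyde | C[C@H](CCCCCCCCc1ccccc1)C[C@]1(C)C[C@H](C)[C@H](CC=O)OO1 | intermediate (not isolated)
24 | 2-[(3S,4S,6R)-4,6-dimethyl-6-[(2R)-2-methyl-10-phenyldecyl]-1,2-dioxan-3-yl]acetic acid | C[C@H](CCCCCCCCc1ccccc1)C[C@]1(C)C[C@H](C)[C@H](CC(=O)O)OO1 | target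

## Step count and least certain steps

Total: 18 steps. Longest linear sequence: 13 steps (steps 1–6 and 12–18, from 1). The C3 fragment needs steps 7–11 before it joins at step 12.

**Step 15 (key step).** Both alkenes are hindered (a vinyl group on a quaternary carbon and a 1,1-disubstituted alkene), so initiation and turnover may be slow. Catalyst decay, and deoxygenation of the peroxide by the PCy3 released on initiation, could then overtake ring closure. A first remedy within the step is the phosphine-free second-generation Hoveyda–Grubbs catalyst RuCl2(=CH-C6H4-2-OiPr)(H2IMes).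

Fallback, a relay ring closure: it sets out from 18. Wittig reaction with the ylide from hex-5-en-1-yl(triphenyl)phosphonium bromide and KN(SiMe3)2 gives the Z-configured relay substrate tert-butyl(dimethyl){[(3S)-4-methyl-3-{[(6Z,8R,10R)-8,10-dimethyl-18-phenyloctadeca-1,6-dien-8-yl]peroxy}pent-4-en-1-yl]oxy}silane F1. The catalyst loads on the unhindered terminal alkene of F1, expels cyclopentene, and so places ruthenium on C5 without having to attack the hindered vinyl group. Closure onto the isopropenyl group then returns the route to 20.

**Step 12.** The bulky peroxide anion may attack the alkene terminus (allylic transposition), the allylic mesylate may ionise with loss of configuration at C3, or elimination to the diene may take over.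

Fallback, reversal of roles: it sets out from 16. Excess aqueous H2O2 with KOH in MeOH at 0 °C displaces the mesylate with inversion, using a small nucleophile in large excess, to give tert-butyl{[(3S)-3-hydroperoxy-4-methylpent-4-en-1-yl]oxy}dimethylsilane F2. F2 then opens epoxy alcohol 8 at the tertiary carbon under H3PMo12O40 catalysis in Et2O, with inversion at C6, and the route is rejoined at 17. The catalyst loading is kept low because heteropolyacids can also cleave silyl ethers. This path also avoids isolating hydroperoxide 9.

**Step 16.** Hydrogen transfer from diimide to a trisubstituted alkene flanked by a quaternary carbon may be slow, so that diimide disproportionates before it reduces. Facial selectivity may also be incomplete, which would give the C4 epimer.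

Fallback, a change of reductant class: it sets out from 20. Hydrogenation with H2 (1 atm) over PtO2 or 5% Rh/Al2O3 in EtOAc at 0 °C, stopped after one equivalent, returns to 21. This kind of surface hydrogenation is how the alkene of ascaridole has been saturated with the O–O bond kept, and it is more sensitive to the shielding by the C3 and C6 substituents. It makes no new compound.

**Step 10.** The selectivity factor of the kinetic resolution may be modest for an alcohol whose alkene is 1,1-disubstituted, so that 15 is recovered with insufficient enantiomeric purity at acceptable conversion. The error would appear after step 12 as the C3 epimer.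

Fallback, asymmetric reduction instead of resolution: it sets out from 14. Oxidation with Dess–Martin periodinane gives 5-{[tert-butyl(dimethyl)silyl]oxy}-2-methylpent-1-en-3-one F3. Corey–Bakshi–Shibata reduction with the (S)-methyl oxazaborolidine catalyst and catecholborane in toluene at −78 °C, with the isopropenyl group as the large substituent, returns to 15 and uses all of the material.

## Further compounds

F1 | step 15 | tert-butyl(dimethyl){[(3S)-4-methyl-3-{[(6Z,8R,10R)-8,10-dimethyl-18-phenyloctadeca-1,6-dien-8-yl]peroxy}pent-4-en-1-yl]oxy}silane | C[C@H](CCCCCCCCc1ccccc1)C[C@](C)(/C=C\CCCC=C)OO[C@@H](CCO[Si](C)(C)C(C)(C)C)C(C)=C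
F2 | step 12 | tert-butyl{[(3S)-3-hydroperoxy-4-methylpent-4-en-1-yl]oxy}dimethylsilane | OO[C@@H](CCO[Si](C)(C)C(C)(C)C)C(C)=C
F0 | step 16 | none | none
F3 | step 10 | 5-{[tert-butyl(dimethyl)silyl]oxy}-2-methylpent-1-en-3-one | C=C(C)C(=O)CCO[Si](C)(C)C(C)(C)C
A1 | alternative 1 | (1S,4R,8S)-1,8-dimethyl-2,3-dioxabicyclo[2.2.2]oct-5-ene | C1=C[C@]2(C)C[C@H](C)[C@H]1OO2
A2 | alternative 1 | (5S)-1,5-dimethylcyclohexa-1,3-diene | CC1=CC=C[C@@H](C)C1
A3 | alternative 2 | (4S,4'S)-3,3'-[(2S,2'S)-3,3'-(1,3-dioxolane-2,2-diyl)bis(2-methylpropanoyl)]bis(4-benzyl-1,3-oxazolidin-2-one) | O=C([C@@H](C)CC1(C[C@H](C)C(=O)N2[C@@H](Cc3ccccc3)COC2=O)OCCO1)N1[C@@H](Cc2ccccc2)COC1=O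
A4 | alternative 2 | (4S,4'S)-3,3'-[3,3'-(1,3-dioxolane-2,2-diyl)dipropanoyl]bis(4-benzyl-1,3-oxazolidin-2-one) | O=C(CCC1(CCC(=O)N2[C@@H](Cc3ccccc3)COC2=O)OCCO1)N1[C@@H](Cc2ccccc2)COC1=O
A5 | alternative 3 | (4S,6R)-4,6-dimethyl-6-[(2R)-2-methyl-10-phenyldecyl]-1,2-dioxan-3-ol (anomers at C3) | C[C@H](CCCCCCCCc1ccccc1)C[C@]1(C)C[C@H](C)C(O)OO1
A6 | alternative 3 | (4R)-2,4-dimethyl-12-phenyldodec-1-ene | C[C@H](CCCCCCCCc1ccccc1)CC(C)=C
A7 | alternative 3 | propanal | CCC=O
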